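**Plan**
- Retrosynthetic cuts (gibberellane numbering): C13–C16 (ring D), C1=C2 (ring A), then C4–C3, C4–C5, C10–C1 and O–C19 (lactone and ring A carbons hung on a ring B ketone), C8–C14 (ring C), C13–C14, and finally C9–C11, C8–C15 and C6–C7 on a cyclopentenone.
- Forward: ring B is the commercial (R)-4-silyloxycyclopentenone. Three-component coupling and carbonylation give a C6=C8 enoate, ring C is closed by conjugate addition, then the 19,10-lactone, ring A (metathesis), the 1β-hydroxy-2β,3β-epoxide and last ring D.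
- Enabling feature: C8 is the β-carbon of the ring B enoate (C7 ester on C6). C14 is the acidic carbon of a C13 β-keto ester tethered to C9 through C11–C12, so one 6-exo conjugate addition makes ring C and the quaternary spiro carbon C8.
- Stereochemistry: C9 comes from the silyloxy stereocentre of 1 (anti cuprate addition). C8, C6, C5, C10, C4, C1–C3 and C13 follow from C9 by ring fusion, convex-face attack and directed oxygen transfer.

Key step: step 6

Remark: gibberellane numbering and the usual α/β convention are used throughout; 1–3 and all reagents are taken as commercial; C14 in 10 and 11 and C4 in 16–18 are formed as mixtures and are removed or reset later.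

**Step 1**
Reactants: 1 (R)-4-[(tert-butyldimethylsilyl)oxy]cyclopent-2-en-1-one; 2 but-3-en-1-ylmagnesium bromide; 3 3-bromo-1-(trimethylsilyl)prop-1-yne
Product: 5 (2,3-trans-3,4-trans)-3-(but-3-enyl)-4-(tert-butyldimethylsilyloxy)-2-[3-(trimethylsilyl)prop-2-ynyl]cyclopentan-1-one, via bromomagnesium enolate 4 (not isolated)
Conditions: CuBr·SMe2 (10 mol%), THF, −78 °C; then HMPA, 3, −78 → −30 °C
Reagents that add atoms: none
Why: Copper-catalysed conjugate addition of the Grignard reagent anti to the 4-silyloxy group sets C9, and the regiodefined enolate is alkylated in situ trans to the new side chain (three-component coupling of the prostaglandin type).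

**Step 2**
Reactants: 5 ring B ketone
Product: 6 C6 enol triflate (C6=C8)
Conditions: Tf2O, 2,6-di-tert-butyl-4-methylpyridine, CH2Cl2, 0 °C → rt
Reagents that add atoms: triflic anhydride, O=S(=O)(OS(=O)(=O)C(F)(F)F)C(F)(F)F
Why: Electrophilic O-triflation under equilibrating, non-basic conditions should give the more substituted C6=C8 enol triflate without base-induced loss of the β-silyloxy group (vinyl triflate formation).

**Step 3**
Reactants: 6 enol triflate
Product: 7 2-(trimethylsilyl)ethyl enoate (C7 ester on C6)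
Conditions: Pd(OAc)2 (5 mol%), PPh3, CO (1 atm), 2-(trimethylsilyl)ethanol, Et3N, DMF, 60 °C
Reagents that add atoms: carbon monoxide, [C-]#[O+]; 2-(trimethylsilyl)ethanol, C[Si](C)(C)CCO
Why: Palladium-catalysed alkoxycarbonylation of the vinyl triflate installs C7 as an ester that fluoride removes at the end.

**Step 4**
Reactants: 7 enoate
Product: 8 aldehyde (C13 = CHO)
Conditions: O3, CH2Cl2–MeOH, pyridine, −78 °C; then PPh3
Reagents that add atoms: ozone, [O-][O+]=O
Why: Ozonolysis with reductive work-up should cleave the terminal alkene far faster than the electron-poor tetrasubstituted enoate or the silylalkyne.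

**Step 5**
Reactants: 8 aldehyde
Product: 9 allyl β-keto ester (C9–CH2CH2–CO–CH2–CO2allyl)
Conditions: allyl diazoacetate, SnCl2 (10 mol%), CH2Cl2, rt
Reagents that add atoms: allyl diazoacetate, C=CCOC(=O)C=[N+]=[N-]
Why: The Roskamp homologation converts the aldehyde into the β-keto ester under neutral conditions, creating the C13–C14 bond without touching C9, which is γ to the enoate.

**Step 6**
Reactants: 9 allyl β-keto ester
Product: 10 cis-fused ring B/C β-keto ester with quaternary C8
Conditions: Cs2CO3 (0.3 equiv), MeCN, 40 °C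
Reagents that add atoms: none
Why: Carbonate deprotonates only the β-keto ester carbon C14, whose enolate adds to C8, the β-carbon of the ring B enoate, and the resulting C6 ester enolate is protonated (intramolecular Michael addition, closest to the base-mediated cyclisations of β-keto esters onto unsaturated esters used for hydrindanes). Ring C closes in the 6-exo-trig mode. C8 is set by the tether, because C14 must arrive on the face of ring B that carries the C9–C11 bond, so the B/C fusion is cis and the propargyl arm ends up β. C6 is set under thermodynamic control with the ester on the convex β face trans to the new C8–C14 bond, since the addition is reversible until the stabilised β-keto ester enolate of the product forms; the C14 stereocentre is removed in step 7. The step needs chemoselective enolisation, secured by the gap of more than ten pK units between the β-keto ester and the γ-hydrogens at C9 and C15, and a single site of attack, secured because C14 is the only nucleophilic carbon in reach and C8 the only electrophilic one.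

**Step 7**
Reactants: 10 ring B/C β-keto ester
Product: 12 ring C ketone (13-oxo, C14 = CH2), via β-keto acid 11 (not isolated)
Conditions: Pd(PPh3)4 (5 mol%), morpholine, THF, rt
Reagents that add atoms: none
Why: Zerovalent palladium transfers the allyl group to morpholine (Tsuji–Trost deallylation) and the freed β-keto acid loses CO2 at room temperature.

**Step 8**
Reactants: 12 ring C ketone
Product: 13 dioxolane ketal (13,13-ethylenedioxy)
Conditions: 1,2-bis(trimethylsilyloxy)ethane, TMSOTf (5 mol%), CH2Cl2, −78 → −20 °C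
Reagents that add atoms: 1,2-bis(trimethylsilyloxy)ethane, C[Si](C)(C)OCCO[Si](C)(C)C
Why: Silyl triflate-catalysed ketalisation at low temperature masks the only ketone without disturbing the silyl ether or the esters.

**Step 9**
Reactants: 13 dioxolane ketal
Product: 14 alcohol (10β-OH)
Conditions: HF·pyridine, pyridine, THF, 0 °C → rt
Reagents that add atoms: none
Why: Buffered HF should cleave the secondary silyl ether selectively, leaving the silylalkyne, the 2-(trimethylsilyl)ethyl ester and the dioxolane (selective desilylation).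

**Step 10**
Reactants: 14 alcohol
Product: 15 ring B ketone (10-oxo)
Conditions: Dess–Martin periodinane, NaHCO3, CH2Cl2, rt
Reagents that add atoms: none
Why: Dess–Martin oxidation gives the C10 ketone, and C9, now epimerisable, is held by the cis B/C fusion.

**Step 11**
Reactants: 15 ring B ketone
Product: 16 alkylated ketone: 5α-[1-(ethoxycarbonyl)ethyl]-10-oxo compound (C4 epimers)
Conditions: LiN(iPr)2, THF, −78 °C; then ethyl (S)-2-(triflyloxy)propanoate, −78 → −40 °C
Reagents that add atoms: ethyl (S)-2-{[(trifluoromethyl)sulfonyl]oxy}propanoate, CCOC(=O)[C@H](C)OS(=O)(=O)C(F)(F)F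
Why: Kinetic deprotonation occurs at the C5 methylene and not at the C9 methine, and SN2 alkylation of this enolate by the lactate triflate takes place anti to the adjacent C6 ester, setting C5, while the C4 configuration is immaterial because step 13 resets it (enolate alkylation).

**Step 12**
Reactants: 16 alkylated ketone
Product: 18 vinyl lactone: 19,10α-lactone carrying a 10β-vinyl group (C4 epimers), via hydroxy ester 17 (not isolated)
Conditions: CH2=CHMgBr, CeCl3, THF, −78 → 0 °C; then rt
Reagents that add atoms: vinylmagnesium bromide, C=C[Mg]Br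
Why: The reagent made from CH2=CHMgBr and CeCl3 should add to the hindered, enolisable C10 ketone from the β face, away from the α substituents at C5 and C9, and the α-alkoxide then closes the cis-fused γ-lactone onto the ethyl ester (CeCl3-mediated 1,2-addition and lactonisation).

**Step 13**
Reactants: 18 vinyl lactone
Product: 19 allyl vinyl lactone (quaternary C4 with 4β-methyl; allyl cis to the 10-vinyl group)
Conditions: LiN(iPr)2, THF–HMPA, −78 °C; allyl bromide
Reagents that add atoms: allyl bromide, C=CCBr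
Why: LiN(iPr)2 should remove the lactone C4–H faster than the more hindered C6–H of the ester, and the lactone enolate is allylated on its convex face, cis to the C10 vinyl group, which leaves the 18-methyl group β and fixes the C4 quaternary centre (lactone enolate alkylation).

**Step 14**
Reactants: 19 allyl vinyl lactone
Product: 20 tetracyclic Δ1-ene 19,10-lactone (ring A closed)
Conditions: second-generation Grubbs catalyst (5 mol%), CH2Cl2, 40 °C
Reagents that add atoms: none
Why: Ring-closing metathesis of the cis-disposed vinyl and allyl groups forms the C1=C2 bond and ring A, and the hindered silylalkyne should not take part.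

**Step 15**
Reactants: 20 ketal
Product: 21 Δ1-ene lactone with free 13-ketone
Conditions: pyridinium p-toluenesulfonate, acetone–H2O, 50 °C
Reagents that add atoms: water, O
Why: Mild acid-catalysed ketal hydrolysis returns the C13 ketone before ring A is oxidised.

**Step 16**
Reactants: 21 Δ1-ene lactone
Product: 23 epoxy alcohol (1β-hydroxy-2β,3β-epoxide), via allylic hydroperoxide 22 (not isolated)
Conditions: O2, tetraphenylporphyrin (cat.), visible light, Ti(OiPr)4 (10 mol%), CH2Cl2, 0 °C
Reagents that add atoms: dioxygen, O=O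
Why: Singlet oxygen should attack C1=C2 on the β face, away from the lactone bridge, with abstraction of H-3 (Schenck ene reaction; C10 has no hydrogen, so only the 1-hydroperoxy-2-ene can form), and Ti(OiPr)4 then transfers the distal oxygen to the new C2=C3 bond syn to the resulting hydroxyl (titanium-catalysed hydroxy-epoxidation).

**Step 17**
Reactants: 23 epoxy alcohol
Product: 24 terminal alkyne
Conditions: K2CO3 (cat.), MeOH, 0 °C
Reagents that add atoms: none
Why: Base-catalysed methanolysis of the alkynyl C–Si bond frees the terminal alkyne (protodesilylation), and the cis-epoxy alcohol cannot undergo Payne rearrangement.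

**Step 18**
Reactants: 24 alkynyl ketone
Product: 25 2-(trimethylsilyl)ethyl ester of the target gibberellin (rings A to D complete)
Conditions: SmI2 (2.5 equiv), HMPA, t-BuOH, THF, −78 → 0 °C
Reagents that add atoms: none
Why: Single-electron reduction gives the C13 ketyl, which adds 5-exo-dig to the internal alkyne carbon C16; reduction and protonation of the vinyl radical give the bicyclo[3.2.1]octane with the bridgehead 13-hydroxyl and exocyclic methylene (SmI2 ketyl–alkyne cyclisation), the C13 configuration being dictated by the bridge.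

**Step 19**
Reactants: 25 2-(trimethylsilyl)ethyl ester
Product: 26 target gibberellin (2β,3β-epoxy-1β,10α,13-trihydroxy-20-norgibberell-16-ene-7,19-dioic acid 19,10-lactone)
Conditions: Bu4NF, THF, 0 °C; then dilute HCl to pH 3
Reagents that add atoms: none
Why: Fluoride-induced β-elimination cleaves the 2-(trimethylsilyl)ethyl ester under conditions that should spare the epoxide, the lactone and the tertiary allylic alcohol.

**Compound list**
1 | (R)-4-[(tert-butyldimethylsilyl)oxy]cyclopent-2-en-1-one (carbonyl = C6, silyloxy carbon = C10) | O=C1C=C[C@H](O[Si](C)(C)C(C)(C)C)C1 | starting material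
2 | but-3-en-1-ylmagnesium bromide | C=CCC[Mg]Br | starting material
3 | 3-bromo-1-(trimethylsilyl)prop-1-yne | C[Si](C)(C)C#CCBr | starting material
4 | bromomagnesium enolate (C6–O–MgBr, C6=C8) with 9α-but-3-enyl and 10β-silyloxy groups | Br[Mg]OC1=C[C@@H](CCC=C)[C@H](O[Si](C)(C)C(C)(C)C)C1 | intermediate
5 | ring B ketone: C6=O, 8β-CH2C≡CSiMe3, 9α-but-3-enyl, 10β-OTBS (2,3-trans-3,4-trans) | O=C1[C@H](CC#C[Si](C)(C)C)[C@@H](CCC=C)[C@H](O[Si](C)(C)C(C)(C)C)C1 | intermediate
6 | C6 enol triflate (C6=C8) of 5 | O=S(=O)(OC1=C(CC#C[Si](C)(C)C)[C@@H](CCC=C)[C@H](O[Si](C)(C)C(C)(C)C)C1)C(F)(F)F | intermediate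
7 | 2-(trimethylsilyl)ethyl ring B enoate (C7 ester on C6, C6=C8) | C[Si](C)(C)CCOC(=O)C1=C(CC#C[Si](C)(C)C)[C@@H](CCC=C)[C@H](O[Si](C)(C)C(C)(C)C)C1 | intermediate
8 | aldehyde: 9α-(3-oxopropyl) enoate | C[Si](C)(C)CCOC(=O)C1=C(CC#C[Si](C)(C)C)[C@@H](CCC=O)[C@H](O[Si](C)(C)C(C)(C)C)C1 | intermediate
9 | allyl β-keto ester: 9α-CH2CH2C(=O)CH2CO2allyl enoate | C[Si](C)(C)CCOC(=O)C1=C(CC#C[Si](C)(C)C)[C@@H](CCC(=O)CC(=O)OCC=C)[C@H](O[Si](C)(C)C(C)(C)C)C1 | intermediate
10 | cis-fused ring B/C β-keto ester: quaternary C8 (β-propargyl arm), 13-oxo, 14-CO2allyl (C14 epimers), 6β-ester, 10β-OTBS | C[Si](C)(C)CCOC(=O)[C@H]1C[C@@H](O[Si](C)(C)C(C)(C)C)[C@@H]2CCC(=O)C(C(=O)OCC=C)[C@]12CC#C[Si](C)(C)C | intermediate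
11 | β-keto acid (14-CO2H) | C[Si](C)(C)CCOC(=O)[C@H]1C[C@@H](O[Si](C)(C)C(C)(C)C)[C@@H]2CCC(=O)C(C(=O)O)[C@]12CC#C[Si](C)(C)C | intermediate
12 | ring C ketone (13-oxo, C14 = CH2) | C[Si](C)(C)CCOC(=O)[C@H]1C[C@@H](O[Si](C)(C)C(C)(C)C)[C@@H]2CCC(=O)C[C@]12CC#C[Si](C)(C)C | intermediate
13 | dioxolane ketal (13,13-ethylenedioxy) | C[Si](C)(C)CCOC(=O)[C@H]1C[C@@H](O[Si](C)(C)C(C)(C)C)[C@@H]2CCC3(OCCO3)C[C@]12CC#C[Si](C)(C)C | intermediate
14 | alcohol (10β-OH) | C[Si](C)(C)CCOC(=O)[C@H]1C[C@@H](O)[C@@H]2CCC3(OCCO3)C[C@]12CC#C[Si](C)(C)C | intermediate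
15 | ring B ketone (10-oxo) | C[Si](C)(C)CCOC(=O)[C@H]1CC(=O)[C@@H]2CCC3(OCCO3)C[C@]12CC#C[Si](C)(C)C | intermediate
16 | alkylated ketone: 5α-[1-(ethoxycarbonyl)ethyl]-10-oxo compound (5β-H; C4 epimers) | C[Si](C)(C)CCOC(=O)[C@H]1[C@H](C(C)C(=O)OCC)C(=O)[C@@H]2CCC3(OCCO3)C[C@]12CC#C[Si](C)(C)C | intermediate
17 | hydroxy ester: 10α-hydroxy-10β-vinyl ethyl ester (C4 epimers) | C[Si](C)(C)CCOC(=O)[C@H]1[C@H](C(C)C(=O)OCC)[C@@](O)(C=C)[C@@H]2CCC3(OCCO3)C[C@]12CC#C[Si](C)(C)C | intermediate
18 | vinyl lactone: 19,10α-lactone with 10β-vinyl group (C4–H, C4 epimers) | C[Si](C)(C)CCOC(=O)[C@H]1[C@@H]4C(C)C(=O)O[C@]4(C=C)[C@@H]2CCC3(OCCO3)C[C@]12CC#C[Si](C)(C)C | intermediate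
19 | allyl vinyl lactone: 4-allyl-4β-methyl (allyl cis to the 10-vinyl group) | C[Si](C)(C)CCOC(=O)[C@H]1[C@@H]4[C@@](C)(CC=C)C(=O)O[C@]4(C=C)[C@@H]2CCC3(OCCO3)C[C@]12CC#C[Si](C)(C)C | intermediate
20 | tetracyclic Δ1-ene 19,10-lactone (rings A, B, C) with 13-ketal | C[Si](C)(C)CCOC(=O)[C@H]1[C@@H]4[C@@]5(C)CC=C[C@@]4(OC5=O)[C@@H]2CCC3(OCCO3)C[C@]12CC#C[Si](C)(C)C | intermediate
21 | Δ1-ene 19,10-lactone 13-ketone | C[Si](C)(C)CCOC(=O)[C@H]1[C@@H]4[C@@]5(C)CC=C[C@@]4(OC5=O)[C@@H]2CCC(=O)C[C@]12CC#C[Si](C)(C)C | intermediate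
22 | allylic hydroperoxide: 1β-hydroperoxy-Δ2-ene lactone | C[Si](C)(C)CCOC(=O)[C@H]1[C@@H]4[C@@]5(C)C=C[C@@H](OO)[C@@]4(OC5=O)[C@@H]2CCC(=O)C[C@]12CC#C[Si](C)(C)C | intermediate
23 | epoxy alcohol: 1β-hydroxy-2β,3β-epoxy lactone (13-ketone, silylalkyne) | C[Si](C)(C)CCOC(=O)[C@H]1[C@@H]4[C@@]5(C)[C@H]6O[C@H]6[C@@H](O)[C@@]4(OC5=O)[C@@H]2CCC(=O)C[C@]12CC#C[Si](C)(C)C | intermediate
24 | terminal alkyne (8β-prop-2-ynyl) | C[Si](C)(C)CCOC(=O)[C@H]1[C@@H]4[C@@]5(C)[C@H]6O[C@H]6[C@@H](O)[C@@]4(OC5=O)[C@@H]2CCC(=O)C[C@]12CC#C | intermediate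
25 | 2-(trimethylsilyl)ethyl 7-ester of the target gibberellin | C=C1C[C@]23C[C@@]1(O)CC[C@H]2[C@@]12OC(=O)[C@@](C)([C@H]1[C@@H]3C(=O)OCC[Si](C)(C)C)[C@H]1O[C@H]1[C@H]2O | intermediate
26 | target gibberellin: 2β,3β-epoxy-1β,10α,13-trihydroxy-20-norgibberell-16-ene-7,19-dioic acid 19,10-lactone | C=C1C[C@]23C[C@@]1(O)CC[C@H]2[C@@]12OC(=O)[C@@](C)([C@H]1[C@@H]3C(=O)O)[C@H]1O[C@H]1[C@H]2O | target

**Step count**
Total steps: 19. Longest linear sequence: 19 (from 1).

**Steps most likely to fail**

1. Step 6. The conjugate addition to a fully substituted β-carbon may be slow, so that retro-addition or base-induced deconjugation of the enoate competes. The fallback is a radical ring closure that sets out from 8 and returns at 12. Sulfonium ylide epoxidation of aldehyde 8 (Me3S+ I−, KN(SiMe3)2) should give the terminal C13–C14 epoxide F1. LiI and AcOH open it at the terminal carbon to the iodohydrin F2. Bu3SnH with AIBN generates the C14 radical, which closes 6-exo onto C8 (Giese-type cyclisation) to the ring C alcohol F3, with C6 equilibrated by DBU if needed. Dess–Martin oxidation of F3 then gives ketone 12.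

2. Step 2. Enolisation may be poorly regioselective, with triflation toward C5, and the acid formed may cause loss of the silyloxy group. The fallback sets out from 5 and returns at 6. Thermodynamic silylation (TMSCl, NaI, Et3N, MeCN) should give the tetrasubstituted trimethylsilyl enol ether F4, which is separated from its regioisomer (hydrolysed back to 5). MeLi then regenerates the C6=C8 lithium enolate regiospecifically and PhNTf2 converts it into 6.

3. Step 16. The ene reaction of the cis-disubstituted alkene may be sluggish, and oxygen transfer from the hydroperoxide may be incomplete or unselective. The fallback sets out from 21 and returns at 23. Dimethyldioxirane in acetone should epoxidise the β face, without Baeyer–Villiger oxidation of the ketone, to give the 1β,2β-epoxide F5. PhSeNa opens it at C2 to the 2α-phenylseleno-1β-ol F6. H2O2 oxidation and selenoxide syn-elimination away from the carbinol give the 1β-hydroxy-2-ene F7. Hydroxyl-directed epoxidation with VO(acac)2 and t-BuOOH then gives 23.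

**Further compounds**
F1 | step 6 | terminal epoxide: 9α-[2-(oxiran-2-yl)ethyl] enoate (C13 epimers) | C[Si](C)(C)CCOC(=O)C1=C(CC#C[Si](C)(C)C)[C@@H](CCC2CO2)[C@H](O[Si](C)(C)C(C)(C)C)C1
F2 | step 6 | iodohydrin: 9α-(3-hydroxy-4-iodobutyl) enoate (C13 epimers) | C[Si](C)(C)CCOC(=O)C1=C(CC#C[Si](C)(C)C)[C@@H](CCC(O)CI)[C@H](O[Si](C)(C)C(C)(C)C)C1
F3 | step 6 | cis-fused ring B/C 13-alcohol (C13 epimers) | C[Si](C)(C)CCOC(=O)[C@H]1C[C@@H](O[Si](C)(C)C(C)(C)C)[C@@H]2CCC(O)C[C@]12CC#C[Si](C)(C)C
F4 | step 2 | tetrasubstituted trimethylsilyl enol ether (C6=C8) of 5 | C[Si](C)(C)OC1=C(CC#C[Si](C)(C)C)[C@@H](CCC=C)[C@H](O[Si](C)(C)C(C)(C)C)C1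
F5 | step 16 | 1β,2β-epoxy lactone | C[Si](C)(C)CCOC(=O)[C@H]1[C@@H]4[C@@]5(C)C[C@H]6O[C@H]6[C@@]4(OC5=O)[C@@H]2CCC(=O)C[C@]12CC#C[Si](C)(C)C
F6 | step 16 | 2α-phenylseleno-1β-hydroxy lactone | C[Si](C)(C)CCOC(=O)[C@H]1[C@@H]4[C@@]5(C)C[C@H]([Se]c6ccccc6)[C@@H](O)[C@@]4(OC5=O)[C@@H]2CCC(=O)C[C@]12CC#C[Si](C)(C)C
F7 | step 16 | 1β-hydroxy-Δ2-ene lactone | C[Si](C)(C)CCOC(=O)[C@H]1[C@@H]4[C@@]5(C)C=C[C@@H](O)[C@@]4(OC5=O)[C@@H]2CCC(=O)C[C@]12CC#C[Si](C)(C)C
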